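**Plan**
Labels: ring A is the benzo ring (C4a to C8a) with the C5 methoxy group and the C7 side chain; ring B is the dioxane (O1, C2 bearing the aryl group, C3 bearing the methyl group, O4); ring C is the 3,4,5-trimethoxyphenyl group.
Retrosynthetic cuts, in order: the side-chain C=C bond (back to the C7 aldehyde), the methyl C–H (back to CH2I), the O4–C3 bond of ring B, and last the O1–C2 bond, leaving a ring C cinnamyl carbonate and 5-hydroxyvanillin masked at O4.
Enabling feature: C3 and its methyl carbon are the two carbons of a vinyl group on C2, and the C4a hydroxyl of ring A sits where attack on the inner vinyl carbon closes the six-membered ring B.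
Forward: rings A and C are joined at O1–C2 by iridium-catalysed allylic etherification, the O4 acetal is removed, iodine closes ring B, the iodide is reduced to the methyl group, and a two-carbon Wittig reaction finishes the side chain.
Stereochemistry: C2 comes from the chiral iridium–phosphoramidite catalyst, C3 from C2 by substrate control in the ring closure (trans), and the E alkene from the stabilised ylide.
O4 is carried as a SEM acetal, because a silyl ether on this catechol would shift to the neighbouring aryloxide under the basic coupling conditions and scramble the regiochemistry.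

Key step: step 6

Assumption: the (Ra,Rc,Rc) enantiomer of the phosphoramidite is taken to deliver the (R)-configured branched ether from an (E)-cinnamyl carbonate; if a first run shows the opposite sense, the (Sa,Sc,Sc) ligand replaces it with nothing else changed.

**Route**

Step 1
Reactants: 1 methyl (E)-3-(3,4,5-trimethoxyphenyl)prop-2-enoate
Product: 2 (E)-3-(3,4,5-trimethoxyphenyl)prop-2-en-1-ol
Conditions: i-Bu2AlH (2.5 equiv), CH2Cl2, −78 to 0 °C; aq. potassium sodium tartrate
Reagents that add atoms: none
Why: Aluminium hydride reduction of a conjugated ester at low temperature proceeds by 1,2-addition and should give the allylic alcohol with the E alkene intact.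

Step 2
Reactants: 2 (E)-3-(3,4,5-trimethoxyphenyl)prop-2-en-1-ol
Product: 3 methyl (E)-3-(3,4,5-trimethoxyphenyl)prop-2-en-1-yl carbonate
Conditions: ClCO2Me (1.5 equiv), pyridine (2 equiv), CH2Cl2, 0 °C to rt
Reagents that add atoms: methyl chloroformate, COC(=O)Cl
Why: O-acylation of the primary allylic alcohol with a chloroformate should give the carbonate leaving group needed for the allyl–iridium chemistry.

Step 3
Reactants: 4 5-hydroxyvanillin (3,4-dihydroxy-5-methoxybenzaldehyde)
Product: 5 3-hydroxy-5-methoxy-4-{[2-(trimethylsilyl)ethoxy]methoxy}benzaldehyde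
Conditions: SEMCl (1.0 equiv, slow addition), Li2CO3 (1.1 equiv), DMF, rt
Reagents that add atoms: 2-(trimethylsilyl)ethoxymethyl chloride, C[Si](C)(C)CCOCCl
Why: Williamson-type O-alkylation under weak-base control, in which Li2CO3 ionises only the 4-OH (para to the formyl group and much more acidic than the 3-OH), so the acetal chloride should be taken up at O4 as in the known selective 4-O-alkylations of this catechol aldehyde.

Step 4
Reactants: 3 methyl (E)-3-(3,4,5-trimethoxyphenyl)prop-2-en-1-yl carbonate; 5 3-hydroxy-5-methoxy-4-{[2-(trimethylsilyl)ethoxy]methoxy}benzaldehyde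
Product: 7 (R)-3-methoxy-5-{[1-(3,4,5-trimethoxyphenyl)prop-2-en-1-yl]oxy}-4-{[2-(trimethylsilyl)ethoxy]methoxy}benzaldehyde, via lithium aryloxide 6 (not isolated)
Conditions: 5 (1.5 equiv), LiOt-Bu (1.0 equiv per 5), THF, rt; then 3, [Ir(cod)Cl]2 (2 mol %), (Ra,Rc,Rc)-O,O'-(1,1'-binaphthyl-2,2'-diyl)-N,N-bis(1-phenylethyl)phosphoramidite (4 mol %; pre-activated with n-PrNH2, volatiles removed), THF, 50 °C
Reagents that add atoms: none
Why: Iridium-catalysed asymmetric allylic etherification of a cinnamyl carbonate by an alkali aryloxide, in which the cyclometalated iridium–phosphoramidite complex ionises the carbonate and the aryloxide attacks the aryl-bearing allyl terminus, so the ligand's choice of allyl face should set C2 as R, while the SEM acetal cannot migrate and the aldehyde is inert to the aryloxide.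

Step 5
Reactants: 7 (R)-3-methoxy-5-{[1-(3,4,5-trimethoxyphenyl)prop-2-en-1-yl]oxy}-4-{[2-(trimethylsilyl)ethoxy]methoxy}benzaldehyde
Product: 8 (R)-4-hydroxy-3-methoxy-5-{[1-(3,4,5-trimethoxyphenyl)prop-2-en-1-yl]oxy}benzaldehyde
Conditions: Bu4NF (3 equiv), THF/DMPU, 50 °C; aq. NH4Cl
Reagents that add atoms: none
Why: Fluoride-induced fragmentation of the SEM ether (attack at silicon, loss of ethene and formaldehyde) should release the phenoxide, a good leaving group because it is para to the formyl group, without touching the allylic-benzylic ether, the alkene or the C2 center.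

Step 6
Reactants: 8 (R)-4-hydroxy-3-methoxy-5-{[1-(3,4,5-trimethoxyphenyl)prop-2-en-1-yl]oxy}benzaldehyde
Product: 9 (2S,3R)-3-(iodomethyl)-5-methoxy-2-(3,4,5-trimethoxyphenyl)-2,3-dihydro-1,4-benzodioxine-7-carbaldehyde (trans)
Conditions: I2 (3 equiv), NaHCO3 (3 equiv), MeCN, 0 °C, dark; aq. Na2S2O3
Reagents that add atoms: iodine, II
Why: Iodine reversibly forms an iodonium ion on the only alkene, and the C4a phenoxide of ring A (ionised by NaHCO3) opens it at the inner carbon, anti to iodine, which makes the O4–C3 bond and the primary carbon–iodine bond in one event. The closest known reaction type is the iodoetherification of 2-(allyloxy)phenols to 2-(iodomethyl)-1,4-benzodioxanes. Ring B closes in the 6-exo mode; the 7-endo path to the terminal carbon is slower on ring-size and stereoelectronic grounds. The one new stereocenter, C3, is set by the existing C2 center: in the half-chair transition state the C2–H eclipses the vinyl group (least allylic strain), the trimethoxyphenyl group lies pseudo-equatorial, and the trans ring with both substituents equatorial should result. The step needs 6-exo regioselectivity, trans diastereoselectivity and chemoselectivity for the alkene over both arenes; the tether length, the C2 aryl group and the mildness of I2/NaHCO3 secure these in turn, helped by the formyl group that deactivates ring A, whose positions ortho and para to the hydroxyl are all substituted. The bicarbonate buffer keeps the medium non-acidic, so the ionisable allylic-benzylic aryl ether at C2 should survive.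

Step 7
Reactants: 9 (2S,3R)-3-(iodomethyl)-5-methoxy-2-(3,4,5-trimethoxyphenyl)-2,3-dihydro-1,4-benzodioxine-7-carbaldehyde
Product: 10 (2S,3S)-5-methoxy-3-methyl-2-(3,4,5-trimethoxyphenyl)-2,3-dihydro-1,4-benzodioxine-7-carbaldehyde (trans)
Conditions: (Me3Si)3SiH (1.3 equiv), Et3B (0.2 equiv), air, toluene (0.3 M), rt
Reagents that add atoms: none
Why: Radical chain dehalogenation, in which the silyl radical abstracts iodine and the primary radical takes hydrogen from the silane, run at room temperature and high silane concentration so that hydrogen transfer should outrun β-scission of the β-aryloxy radical and silyl addition to the aldehyde, with neither stereocenter becoming a radical site.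

Step 8
Reactants: 10 (2S,3S)-5-methoxy-3-methyl-2-(3,4,5-trimethoxyphenyl)-2,3-dihydro-1,4-benzodioxine-7-carbaldehyde
Product: 11 (E)-3-[(2S,3S)-5-methoxy-3-methyl-2-(3,4,5-trimethoxyphenyl)-2,3-dihydro-1,4-benzodioxin-7-yl]prop-2-enal (numbering of 9 and 10 kept)
Conditions: Ph3P=CHCHO (1.3 equiv), toluene, 90 °C
Reagents that add atoms: (triphenylphosphoranylidene)acetaldehyde, O=CC=P(c1ccccc1)(c1ccccc1)c1ccccc1
Why: Wittig olefination of the aromatic aldehyde with a stabilised formyl ylide should give the E enal, and the small excess of ylide limits a second homologation of the product.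

**Compound list**

1 | methyl (E)-3-(3,4,5-trimethoxyphenyl)prop-2-enoate | COC(=O)/C=C/c1cc(OC)c(OC)c(OC)c1 | starting material
2 | (E)-3-(3,4,5-trimethoxyphenyl)prop-2-en-1-ol | OC/C=C/c1cc(OC)c(OC)c(OC)c1 | intermediate
3 | methyl (E)-3-(3,4,5-trimethoxyphenyl)prop-2-en-1-yl carbonate | COC(=O)OC/C=C/c1cc(OC)c(OC)c(OC)c1 | intermediate
4 | 5-hydroxyvanillin (3,4-dihydroxy-5-methoxybenzaldehyde) | COc1cc(C=O)cc(O)c1O | starting material
5 | 3-hydroxy-5-methoxy-4-{[2-(trimethylsilyl)ethoxy]methoxy}benzaldehyde | COc1cc(C=O)cc(O)c1OCOCC[Si](C)(C)C | intermediate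
6 | lithium 5-formyl-3-methoxy-2-{[2-(trimethylsilyl)ethoxy]methoxy}phenolate (formed and used in the flask) | [Li+].[O-]c1cc(C=O)cc(OC)c1OCOCC[Si](C)(C)C | intermediate
7 | (R)-3-methoxy-5-{[1-(3,4,5-trimethoxyphenyl)prop-2-en-1-yl]oxy}-4-{[2-(trimethylsilyl)ethoxy]methoxy}benzaldehyde | COc1cc([C@@H](C=C)Oc2cc(C=O)cc(OC)c2OCOCC[Si](C)(C)C)cc(OC)c1OC | intermediate
8 | (R)-4-hydroxy-3-methoxy-5-{[1-(3,4,5-trimethoxyphenyl)prop-2-en-1-yl]oxy}benzaldehyde | COc1cc([C@@H](C=C)Oc2cc(C=O)cc(OC)c2O)cc(OC)c1OC | intermediate
9 | (2S,3R)-3-(iodomethyl)-5-methoxy-2-(3,4,5-trimethoxyphenyl)-2,3-dihydro-1,4-benzodioxine-7-carbaldehyde | COc1cc([C@@H]2Oc3cc(C=O)cc(OC)c3O[C@H]2CI)cc(OC)c1OC | intermediate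
10 | (2S,3S)-5-methoxy-3-methyl-2-(3,4,5-trimethoxyphenyl)-2,3-dihydro-1,4-benzodioxine-7-carbaldehyde | COc1cc([C@@H]2Oc3cc(C=O)cc(OC)c3O[C@H]2C)cc(OC)c1OC | intermediate
11 | (E)-3-[(2S,3S)-5-methoxy-3-methyl-2-(3,4,5-trimethoxyphenyl)-2,3-dihydro-1,4-benzodioxin-7-yl]prop-2-enal | COc1cc([C@@H]2Oc3cc(/C=C/C=O)cc(OC)c3O[C@H]2C)cc(OC)c1OC | target

**Count and risks**

Total step count: 8. Longest linear sequence: 7 steps (1 to 11 through steps 1, 2, 4, 5, 6, 7 and 8); the ring A branch (4 to 11) is 6 steps.

Steps most likely to fail:

Step 6. The facial preference of a terminal vinyl group in the ring closure may be modest, so that part of the material closes to the cis ring under kinetic control. That ring cannot be epimerised afterwards. Slow cyclisation could also let iodine attack ring C. The fallback sets out from 8 and moves the closure to thermodynamic control. Reversible selenoetherification with N-(phenylseleno)phthalimide and catalytic camphorsulfonic acid in CH2Cl2 at rt should equilibrate to the trans selenide (2S,3R)-5-methoxy-3-[(phenylselanyl)methyl]-2-(3,4,5-trimethoxyphenyl)-2,3-dihydro-1,4-benzodioxine-7-carbaldehyde F1. Its carbon–selenium bond is then cut with Bu3SnH and AIBN in toluene at 80 °C, and the route is rejoined at 10.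

Step 4. The ortho-alkoxy aryloxide is hindered and only moderately nucleophilic, so attack on the allyl–iridium intermediate may be slow. The product also carries a good aryloxide leaving group and may re-ionise. Both processes would erode the branched-to-linear ratio and the enantiomeric purity. The fallback sets out from 3 and 5 and forms the O1–C2 bond by stereospecific substitution instead. Carbonate 3 is treated with Et3SiOK, [Ir(cod)Cl]2 and the (Sa,Sc,Sc) ligand in CH2Cl2 at rt, where the small silanolate should give (S)-triethyl{[1-(3,4,5-trimethoxyphenyl)prop-2-en-1-yl]oxy}silane F2. Bu4NF in THF at 0 °C frees (S)-1-(3,4,5-trimethoxyphenyl)prop-2-en-1-ol F3. A Mitsunobu reaction of this alcohol with phenol 5 (PPh3, diisopropyl azodicarboxylate, toluene, −20 to 0 °C) should proceed with inversion and rejoin the route at 7.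

Step 8. The electron-rich aldehyde may react sluggishly, and the product enal may be homologated a second time by the ylide to a dienal. The fallback sets out from 10 and builds the enal in three stages. A Horner–Wadsworth–Emmons reaction with (EtO)2P(O)CH2CO2Et and NaH in THF should give ethyl (E)-3-[(2S,3S)-5-methoxy-3-methyl-2-(3,4,5-trimethoxyphenyl)-2,3-dihydro-1,4-benzodioxin-7-yl]prop-2-enoate F5. Reduction with i-Bu2AlH in CH2Cl2 at −78 °C gives (E)-3-[(2S,3S)-5-methoxy-3-methyl-2-(3,4,5-trimethoxyphenyl)-2,3-dihydro-1,4-benzodioxin-7-yl]prop-2-en-1-ol F6. Oxidation of this allylic alcohol with MnO2 in CH2Cl2 at rt comes back to the route at 11.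

**Further compounds**

F1 | step 6 | (2S,3R)-5-methoxy-3-[(phenylselanyl)methyl]-2-(3,4,5-trimethoxyphenyl)-2,3-dihydro-1,4-benzodioxine-7-carbaldehyde | COc1cc([C@@H]2Oc3cc(C=O)cc(OC)c3O[C@H]2C[Se]c4ccccc4)cc(OC)c1OC
F2 | step 4 | (S)-triethyl{[1-(3,4,5-trimethoxyphenyl)prop-2-en-1-yl]oxy}silane | CC[Si](CC)(CC)O[C@@H](C=C)c1cc(OC)c(OC)c(OC)c1
F3 | step 4 | (S)-1-(3,4,5-trimethoxyphenyl)prop-2-en-1-ol | O[C@@H](C=C)c1cc(OC)c(OC)c(OC)c1
F5 | step 8 | ethyl (E)-3-[(2S,3S)-5-methoxy-3-methyl-2-(3,4,5-trimethoxyphenyl)-2,3-dihydro-1,4-benzodioxin-7-yl]prop-2-enoate | COc1cc([C@@H]2Oc3cc(/C=C/C(=O)OCC)cc(OC)c3O[C@H]2C)cc(OC)c1OC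
F6 | step 8 | (E)-3-[(2S,3S)-5-methoxy-3-methyl-2-(3,4,5-trimethoxyphenyl)-2,3-dihydro-1,4-benzodioxin-7-yl]prop-2-en-1-ol | COc1cc([C@@H]2Oc3cc(/C=C/CO)cc(OC)c3O[C@H]2C)cc(OC)c1OC
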